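Remarks on the chemistry: atoms are labelled on the tetralin skeleton. C1 carries ring C, C2 carries O2 and the carboxyl carbon C9, C3 carries O3 and the hydroxymethyl carbon C10, C4 is the benzylic CH2; ring A is the fused arene and ring B the saturated ring. From the SMILES of the target the descriptors are 1S,2S,3R. Assumption: both antipodes of the diene ligand of step 7 are available, and the one that gives (3S)-13 is used.

## Analysis of the target

Plicatic acid 25 is a 1-aryltetralin. Ring A is a benzo ring with a methoxy group at C6 and a hydroxyl at C7, ring B is the saturated six-membered ring C1 to C4, and ring C is a 3,4-dihydroxy-5-methoxyphenyl group on C1. Ring B carries three contiguous stereocentres: C1 (S, a doubly benzylic methine), C2 (S, fully substituted, with O2–H and C9) and C3 (R, fully substituted, with O3–H and C10). Ring C is cis to O2 and trans to C9; O2 is trans to O3, so O2 is cis to C10 and C9 is cis to O3. The sensitive groups are the catechol of ring C (oxidised by air in base), the electron-rich arenes, and the β-hydroxy acid unit C9–C2–C3–O3, which can cleave by retro-aldol reaction once O3 is a free alkoxide. C1–H also becomes acidic whenever C2 is a carbonyl carbon. The difficulty is the pair of adjacent fully substituted carbinol carbons with a trans diol, which no syn-dihydroxylation can deliver, next to a methine whose configuration must be tied to both. The strategy rests on the atoms C2, O2, C10 and C3: O2 and C10 lie on the same face of ring B, so they can be the members of an oxetane fused to ring B at C2–C3, and a four-membered ring can only be cis-fused. Making that oxetane by joining O2 to C10 and C2 to C3 therefore fixes the trans diol by geometry.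

## Retrosynthetic reasoning

25 from 24. The four benzyl C–O bonds (C7, the two on ring C, and O3) are cut last. The free catechol then never meets base or an oxidant, and the only operation on the polyphenol is a neutral hydrogenolysis. The forward step has to cleave a hindered tertiary benzyl ether at O3 together with three aryl benzyl ethers.

24 from 23 and 22. The 1,3-relationship of O2–H and C10–OH is read as an opened oxetane, so the O2–C10 bond is reconnected. This is where the cis relation of O2 and C10 comes from. Forward, an oxygen nucleophile must attack C10 with O2 as leaving group; C2 is quaternary and acceptor-substituted, so it is not a site for substitution. The ester is saponified while O3 is still benzylated, which blocks retro-aldol cleavage of C2–C3.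

22 from 21. The C2–C3 and O2–C10 bonds are cut together, a retro carbonyl–alkene (2+2) cycloaddition. The C2–C3 bond joins the two quaternary carbons; in polar chemistry C3, an oxygen-bearing carbon, would have to be the nucleophile, and bases are excluded by the acidity of C1–H. An excited C2 carbonyl reverses this polarity. The disconnection gives back an open-chain precursor and accounts for ring B, two stereocentres and the last two skeletal bonds. Forward, the step needs oxygen-to-C10 regiochemistry, control of the C2 face by C1, and a C1 centre that survives.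

21 from 20 and 18. The C2 ketone is removed by functional group interconversion to the ester CH2. The keto group is introduced only one step before irradiation, by enolate hydroxylation and a neutral oxidation, because it is the keto ester that makes C1 labile.

18 from 13 and 16. The C4–C4a bond is cut as an aryl–allyl cross-coupling. The acid-labile enol ether is thus brought in late and carried through only two steps before the key step. Reagent 16 comes from 15 by dehydrochlorination and 15 from 14 by benzylation.

13 from 5 and 12. The C1–ring C bond is cut as an asymmetric conjugate addition of an arylboron reagent to a cinnamate. C1 is the only stereocentre set by a reagent; C2 and C3 follow from it.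

5 from 3 and 4, 3 from 2, 2 from 1. The C1–C2 alkene is made by olefination of aldehyde 3. The bromine of 3, the later site of C4, is introduced para to the benzyloxy group of 2, which comes from 1.

12 from 9, 9 from 8, 8 from 6. The boronic acid comes from bromide 9 by halogen–metal exchange, and the catechol pattern from 6 by a Dakin oxidation and benzylation.

## Alternatives that were turned down

Alternative 1: Ring A is built last. The C4a–C8a and C7–C8 bonds are cut, which leads from tetralone A2 back to the acyclic furyl ynone A1, in which C2 and C3 already sit in an acetonide. Forward, the furan of A1 adds as a diene across the tethered ynone and the oxygen bridge opens to the C7 phenol, so rings A and B arise in one thermal step.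
- For: the C2/C3 diol is made on an open chain, where established asymmetric oxidations of an alkene apply, and the C7 hydroxyl emerges free and regiodefined. On both points this is stronger than the chosen route, which trusts a photochemical step for C2 and C3.
- Against: A2 has no ring C, and C1 is a ketone next to the quaternary C2. Ring C must be added to a hindered carbonyl and the benzylic alcohol removed, with nothing that enforces the cis relation of ring C and O2. The β-oxygenated ketone can fragment by retro-aldol reaction or β-elimination, the methoxyfuran is acid-labile, and the acetonide becomes trans-fused to ring B.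
- Comparison: the chosen route fixes C1 at the outset by a catalytic conjugate addition, uses it to steer C2, and needs three steps after ring closure where this alternative needs at least six.

Alternative 2: The C4–C4a bond is cut. Tetralin A4 is traced back to the oxetan-3-ol A3, in which the ring A benzyl group and the oxetane sit on the quaternary C2 of a tert-butyl dioxolanone. Forward, acid activates the oxetane and ring A attacks one of its two diastereotopic methylene carbons through the position para to the C7 ether. Ring B closes 6-exo-tet, the attacked carbon becomes C4 and the other becomes C10, so C3 is created by desymmetrisation.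
- For: a thermal and scalable ring closure, C2 from well-tried alkylation of a chiral dioxolanone enolate, and a free primary alcohol at C10 without an unmasking step. In these respects it is as strong as or stronger than the chosen route.
- Against: C1 is still CH2 in A4. Ring C would have to be attached to a benzylic methylene beside a quaternary carbon, with no control element for C1. The two oxetane methylenes differ only through the neighbouring dioxolanone, so the C3 selectivity is open, and the tertiary alcohol next to the activated carbon invites a 1,2-shift.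
- Comparison: the chosen route answers the point this alternative leaves open, the C1–C2 relationship, and reaches the whole skeleton in one step.

Alternative 3: The C3–C10 bond is cut. Oxasilolane A6 is traced back to the 1,2-dihydronaphthalene A5, a C3–C4 silyl enol ether whose O2 carries a bromomethyldimethylsilyl group. Forward, under radical chain conditions the silylmethyl radical adds 5-exo to C3 and the benzylic C4 radical is reduced. The cis-fused five-membered ring places C10 cis to O2, and Tamao oxidation would then give the C10 alcohol.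
- For: the same geometric argument as the chosen route, carried by a reaction class of long standing. The unmasking by Tamao oxidation is milder and more dependable than opening a hindered oxetane; here this alternative is stronger.
- Against: the radical must attack the fully substituted, oxygen-bearing alkene carbon in competition with 6-endo attack at C4. A5 presupposes ring B, C1, the C2 carbinol and a C3 ketone, an α-hydroxy β-keto ester prone to retro-Claisen cleavage and α-ketol rearrangement, and the strategy does not say how C2 is set relative to C1. Ring construction, enol ether formation, tethering, cyclisation, oxidation and desilylation all precede deprotection.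
- Comparison: the chosen route forms C2–C3, O2–C10, ring B and both quaternary centres in one step from an open-chain precursor.

Key step: step 13

## Route

Step 1
Reactants: 1 isovanillin
Product: 2 3-(benzyloxy)-4-methoxybenzaldehyde
Conditions: BnBr, K2CO3, DMF, 60 °C
Reagents that add atoms: benzyl bromide, BrCc1ccccc1
Why: Williamson ether synthesis on the only phenol; the benzyl ether later directs bromination para to itself and is removed in the last step.

Step 2
Reactants: 2 3-(benzyloxy)-4-methoxybenzaldehyde
Product: 3 5-(benzyloxy)-2-bromo-4-methoxybenzaldehyde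
Conditions: Br2, NaOAc, AcOH, 20 °C
Reagents that add atoms: bromine, BrBr
Why: Electrophilic aromatic bromination; the position para to the benzyloxy group and ortho to the formyl group is the most activated unhindered site, so the bromine marks the future C4a.

Step 3
Reactants: 3 5-(benzyloxy)-2-bromo-4-methoxybenzaldehyde; 4 trimethyl phosphonoacetate
Product: 5 methyl (2E)-3-[5-(benzyloxy)-2-bromo-4-methoxyphenyl]prop-2-enoate
Conditions: NaH, THF, 0 to 20 °C
Reagents that add atoms: none
Why: Horner–Wadsworth–Emmons olefination; the stabilised phosphonate anion should give the E-cinnamate, and no stereocentre is formed.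

Step 4
Reactants: 6 5-bromo-2-hydroxy-3-methoxybenzaldehyde
Product: 8 5-bromo-3-methoxybenzene-1,2-diol, via 5-bromo-2-hydroxy-3-methoxyphenyl formate 7 (not isolated)
Conditions: 30% H2O2, NaOH, H2O/THF, 0 to 20 °C, N2; then HCl
Reagents that add atoms: hydrogen peroxide, OO
Why: Dakin oxidation of an ortho-hydroxybenzaldehyde; aryl migration gives the formate, which is hydrolysed in the same flask to the catechol.

Step 5
Reactants: 8 5-bromo-3-methoxybenzene-1,2-diol
Product: 9 1,2-bis(benzyloxy)-5-bromo-3-methoxybenzene
Conditions: BnBr, K2CO3, DMF, 60 °C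
Reagents that add atoms: benzyl bromide, BrCc1ccccc1
Why: Double Williamson ether synthesis; the benzyl ethers protect the catechol against oxidation until the last step.

Step 6
Reactants: 9 1,2-bis(benzyloxy)-5-bromo-3-methoxybenzene
Product: 12 [3,4-bis(benzyloxy)-5-methoxyphenyl]boronic acid, via [3,4-bis(benzyloxy)-5-methoxyphenyl]lithium 10 (not isolated), via lithium [3,4-bis(benzyloxy)-5-methoxyphenyl]tri(propan-2-yloxy)borate 11 (not isolated)
Conditions: n-BuLi, THF, −78 °C; B(OiPr)3, −78 to 20 °C; 1 M HCl
Reagents that add atoms: triisopropyl borate, CC(C)OB(OC(C)C)OC(C)C; water, O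
Why: Bromine–lithium exchange is faster than any attack on the ethers at −78 °C; the aryllithium is trapped as the borate and hydrolysed to the boronic acid.

Step 7
Reactants: 5 methyl (2E)-3-[5-(benzyloxy)-2-bromo-4-methoxyphenyl]prop-2-enoate; 12 [3,4-bis(benzyloxy)-5-methoxyphenyl]boronic acid
Product: 13 methyl (3S)-3-[5-(benzyloxy)-2-bromo-4-methoxyphenyl]-3-[3,4-bis(benzyloxy)-5-methoxyphenyl]propanoate
Conditions: [RhCl(C2H4)2]2 (1.5 mol%), 2,5-diphenylbicyclo[2.2.2]octa-2,5-diene (antipode that gives 3S, 3.3 mol%), aq. KOH (10 mol%), 1,4-dioxane/H2O 10:1, 40 °C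
Reagents that add atoms: none
Why: Hayashi–Miyaura conjugate addition; the aryl group passes from boron to the rhodium–diene complex and adds to one enantioface of the cinnamate held by the C2-symmetric diene, which sets C1, and water protonates the rhodium enolate. The aryl bromide should not react with monovalent rhodium at this temperature.

Step 8
Reactants: 14 1,3-dichloropropan-2-ol
Product: 15 {[(1,3-dichloropropan-2-yl)oxy]methyl}benzene
Conditions: benzyl 2,2,2-trichloroacetimidate, TfOH (5 mol%), CH2Cl2/cyclohexane, 20 °C
Reagents that add atoms: benzyl 2,2,2-trichloroacetimidate, ClC(Cl)(Cl)C(=N)OCc1ccccc1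
Why: Acid-catalysed benzylation with the trichloroacetimidate; a basic benzylation would close the chlorohydrin to an epoxide.

Step 9
Reactants: 15 {[(1,3-dichloropropan-2-yl)oxy]methyl}benzene
Product: 16 {[(3-chloroprop-1-en-2-yl)oxy]methyl}benzene
Conditions: KOH (powder), Bu4NHSO4 (5 mol%), THF, 0 to 20 °C
Reagents that add atoms: none
Why: E2 dehydrochlorination under solid–liquid phase transfer; only the hydrogen on the oxygen-bearing carbon can be lost with chloride, which gives the 2-alkoxyallyl chloride, and no second elimination is possible.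

Step 10
Reactants: 13 methyl (3S)-3-[5-(benzyloxy)-2-bromo-4-methoxyphenyl]-3-[3,4-bis(benzyloxy)-5-methoxyphenyl]propanoate; 16 {[(3-chloroprop-1-en-2-yl)oxy]methyl}benzene
Product: 18 methyl (3S)-3-{5-(benzyloxy)-2-[2-(benzyloxy)prop-2-en-1-yl]-4-methoxyphenyl}-3-[3,4-bis(benzyloxy)-5-methoxyphenyl]propanoate, via methyl (3S)-3-[5-(benzyloxy)-4-methoxy-2-(4,4,5,5-tetramethyl-1,3,2-dioxaborolan-2-yl)phenyl]-3-[3,4-bis(benzyloxy)-5-methoxyphenyl]propanoate 17 (not isolated)
Conditions: B2pin2, Pd(OAc)2 (5 mol%), SPhos (10 mol%), KOAc, 1,4-dioxane, 90 °C; then 16, aq. K3PO4, 60 °C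
Reagents that add atoms: none
Why: Miyaura borylation followed in the same flask by Suzuki–Miyaura coupling with the allylic chloride through a π-allyl complex of palladium; both allyl termini are CH2, so only one product can form, and C1 is not touched.

Step 11
Reactants: 18 methyl (3S)-3-{5-(benzyloxy)-2-[2-(benzyloxy)prop-2-en-1-yl]-4-methoxyphenyl}-3-[3,4-bis(benzyloxy)-5-methoxyphenyl]propanoate
Product: 20 methyl (2RS,3S)-3-{5-(benzyloxy)-2-[2-(benzyloxy)prop-2-en-1-yl]-4-methoxyphenyl}-3-[3,4-bis(benzyloxy)-5-methoxyphenyl]-2-hydroxypropanoate, via potassium ester enolate 19 (not isolated)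
Conditions: KN(SiMe3)2, THF, −78 °C; 3-phenyl-2-(phenylsulfonyl)oxaziridine, −78 °C; aq. NH4Cl
Reagents that add atoms: 3-phenyl-2-(phenylsulfonyl)oxaziridine, O=S(=O)(c1ccccc1)N1OC1c1ccccc1
Why: Enolate oxidation with an N-sulfonyloxaziridine; the enolate is far more reactive than the enol ether at −78 °C. The new C2 centre is formed as a mixture of epimers that converge in step 12; C1 is not acidic at this stage.

Step 12
Reactants: 20 methyl (2RS,3S)-3-{5-(benzyloxy)-2-[2-(benzyloxy)prop-2-en-1-yl]-4-methoxyphenyl}-3-[3,4-bis(benzyloxy)-5-methoxyphenyl]-2-hydroxypropanoate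
Product: 21 methyl (3S)-3-{5-(benzyloxy)-2-[2-(benzyloxy)prop-2-en-1-yl]-4-methoxyphenyl}-3-[3,4-bis(benzyloxy)-5-methoxyphenyl]-2-oxopropanoate
Conditions: Dess–Martin periodinane, NaHCO3, CH2Cl2, 0 °C; filtered and used at once
Reagents that add atoms: none
Why: Dess–Martin oxidation of a secondary alcohol under buffered, base-free conditions; the buffer protects the enol ether from the acetic acid set free and no amine is present that could enolise C1.

Step 13
Reactants: 21 methyl (3S)-3-{5-(benzyloxy)-2-[2-(benzyloxy)prop-2-en-1-yl]-4-methoxyphenyl}-3-[3,4-bis(benzyloxy)-5-methoxyphenyl]-2-oxopropanoate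
Product: 22 methyl (2aR,8S,8aS)-2a,6-bis(benzyloxy)-8-[3,4-bis(benzyloxy)-5-methoxyphenyl]-5-methoxy-2a,3,8,8a-tetrahydro-2H-naphtho[2,3-b]oxete-8a-carboxylate
Conditions: hν (365 nm), degassed benzene (5 mM), 10 °C
Reagents that add atoms: none
Why: Excitation of the α-keto ester at its n,π* band (the ethers are transparent at 365 nm) and intersystem crossing give the triplet, whose electrophilic oxygen O2 bonds to the electron-rich terminal carbon C10 of the enol ether, leaving a 1,4-biradical with a captodative radical at C2 and a tertiary α-benzyloxy radical at C3. After spin inversion the two radical centres combine to the C2–C3 bond, which closes the oxetane and ring B in the same event. The closest known reaction type is the Paternò–Büchi reaction of α-keto esters with enol ethers, which gives 3-alkoxyoxetanes with this regiochemistry, together with the intramolecular Paternò–Büchi reaction of alkenyl ketones; an intramolecular case that annulates a six-membered carbocycle in this way is not documented. Ring B closes in the 6-exo sense with respect to the C3=C10 bond, since C2 bonds to the inner alkene carbon, and the oxetane closes by 1,4-biradical recombination, the overall mode being a (2+2) photocycloaddition. C3 is set by geometry, because the four-membered ring can only be cis-fused, so O2 ends cis to C10 and trans to O3. C2 is set by C1: in the reactive conformer the C1–H bond lies beside the ester carbon while ring A delivers the enol ether, so ring C ends trans to the ester and cis to O2. The step needs oxygen-to-C10 regiochemistry, which the polarity of the enol ether and the stability of the C3 radical secure, and it needs the cycloaddition to outrun α-cleavage of the C1–C2 bond and hydrogen abstraction from C4, which the ortho-phenylene tether, a non-polar solvent and long-wavelength light should favour. The methyl ester is kept because it offers no readily abstracted hydrogen for Norrish–Yang chemistry.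

Step 14
Reactants: 22 methyl (2aR,8S,8aS)-2a,6-bis(benzyloxy)-8-[3,4-bis(benzyloxy)-5-methoxyphenyl]-5-methoxy-2a,3,8,8a-tetrahydro-2H-naphtho[2,3-b]oxete-8a-carboxylate
Product: 23 methyl (1S,2S,3R)-3-(acetoxymethyl)-3,7-bis(benzyloxy)-1-[3,4-bis(benzyloxy)-5-methoxyphenyl]-2-hydroxy-6-methoxy-1,2,3,4-tetrahydronaphthalene-2-carboxylate
Conditions: AcOH (20 equiv), BF3·OEt2 (1.5 equiv), CH2Cl2, −20 to 0 °C
Reagents that add atoms: acetic acid, CC(=O)O
Why: Lewis acid-promoted SN2 opening of the oxetane at C10, the only ring carbon open to substitution, since C2 is quaternary and carries the ester; C2 and C3 keep their configuration because neither bond to them is broken. A 1,2-shift to C10 is disfavoured because no substituent on C3 is antiperiplanar to the C10–O2 bond in the four-membered ring.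

Step 15
Reactants: 23 methyl (1S,2S,3R)-3-(acetoxymethyl)-3,7-bis(benzyloxy)-1-[3,4-bis(benzyloxy)-5-methoxyphenyl]-2-hydroxy-6-methoxy-1,2,3,4-tetrahydronaphthalene-2-carboxylate
Product: 24 (1S,2S,3R)-3,7-bis(benzyloxy)-1-[3,4-bis(benzyloxy)-5-methoxyphenyl]-2-hydroxy-3-(hydroxymethyl)-6-methoxy-1,2,3,4-tetrahydronaphthalene-2-carboxylic acid
Conditions: LiOH, THF/MeOH/H2O, 40 °C; then dil. HCl to pH 3
Reagents that add atoms: lithium hydroxide, [Li+].[OH-]
Why: Saponification of the acetate and the methyl ester; the phenols are still benzylated, so base cannot oxidise them, and the benzyl ether on O3 prevents retro-aldol cleavage of the C2–C3 bond.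

Step 16
Reactants: 24 (1S,2S,3R)-3,7-bis(benzyloxy)-1-[3,4-bis(benzyloxy)-5-methoxyphenyl]-2-hydroxy-3-(hydroxymethyl)-6-methoxy-1,2,3,4-tetrahydronaphthalene-2-carboxylic acid
Product: 25 plicatic acid, (1S,2S,3R)-1-(3,4-dihydroxy-5-methoxyphenyl)-2,3,7-trihydroxy-3-(hydroxymethyl)-6-methoxy-1,2,3,4-tetrahydronaphthalene-2-carboxylic acid
Conditions: H2 (1 atm), Pd(OH)2/C, MeOH/EtOAc, 20 °C
Reagents that add atoms: none
Why: Hydrogenolysis of the three aryl benzyl ethers and the tertiary benzyl ether on O3; the skeleton has no benzylic C–O bond, so only the protecting groups are cleaved and the free acid is obtained without exposure to base.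

## Compound list

1 | isovanillin (3-hydroxy-4-methoxybenzaldehyde) | COc1ccc(C=O)cc1O | starting material
2 | 3-(benzyloxy)-4-methoxybenzaldehyde | COc1ccc(C=O)cc1OCc1ccccc1 | intermediate
3 | 5-(benzyloxy)-2-bromo-4-methoxybenzaldehyde | COc1cc(Br)c(C=O)cc1OCc1ccccc1 | intermediate
4 | trimethyl phosphonoacetate | COC(=O)CP(=O)(OC)OC | starting material
5 | methyl (2E)-3-[5-(benzyloxy)-2-bromo-4-methoxyphenyl]prop-2-enoate | COC(=O)/C=C/c1cc(OCc2ccccc2)c(OC)cc1Br | intermediate
6 | 5-bromo-2-hydroxy-3-methoxybenzaldehyde | COc1cc(Br)cc(C=O)c1O | starting material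
7 | 5-bromo-2-hydroxy-3-methoxyphenyl formate | COc1cc(Br)cc(OC=O)c1O | intermediate (not isolated)
8 | 5-bromo-3-methoxybenzene-1,2-diol | COc1cc(Br)cc(O)c1O | intermediate
9 | 1,2-bis(benzyloxy)-5-bromo-3-methoxybenzene | COc1cc(Br)cc(OCc2ccccc2)c1OCc1ccccc1 | intermediate
10 | [3,4-bis(benzyloxy)-5-methoxyphenyl]lithium | [Li]c1cc(OC)c(OCc2ccccc2)c(OCc2ccccc2)c1 | intermediate (not isolated)
11 | lithium [3,4-bis(benzyloxy)-5-methoxyphenyl]tri(propan-2-yloxy)borate | [Li+].CC(C)O[B-](OC(C)C)(OC(C)C)c1cc(OC)c(OCc2ccccc2)c(OCc2ccccc2)c1 | intermediate (not isolated)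
12 | [3,4-bis(benzyloxy)-5-methoxyphenyl]boronic acid | OB(O)c1cc(OC)c(OCc2ccccc2)c(OCc2ccccc2)c1 | intermediate
13 | methyl (3S)-3-[5-(benzyloxy)-2-bromo-4-methoxyphenyl]-3-[3,4-bis(benzyloxy)-5-methoxyphenyl]propanoate | COc1cc(Br)c(cc1OCc1ccccc1)[C@H](c1cc(OCc3ccccc3)c(OCc3ccccc3)c(OC)c1)CC(=O)OC | intermediate
14 | 1,3-dichloropropan-2-ol | OC(CCl)CCl | starting material
15 | {[(1,3-dichloropropan-2-yl)oxy]methyl}benzene | ClCC(CCl)OCc1ccccc1 | intermediate
16 | {[(3-chloroprop-1-en-2-yl)oxy]methyl}benzene | C=C(CCl)OCc1ccccc1 | intermediate
17 | methyl (3S)-3-[5-(benzyloxy)-4-methoxy-2-(4,4,5,5-tetramethyl-1,3,2-dioxaborolan-2-yl)phenyl]-3-[3,4-bis(benzyloxy)-5-methoxyphenyl]propanoate | COc1cc(B2OC(C)(C)C(C)(C)O2)c(cc1OCc1ccccc1)[C@H](c1cc(OCc3ccccc3)c(OCc3ccccc3)c(OC)c1)CC(=O)OC | intermediate (not isolated)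
18 | methyl (3S)-3-{5-(benzyloxy)-2-[2-(benzyloxy)prop-2-en-1-yl]-4-methoxyphenyl}-3-[3,4-bis(benzyloxy)-5-methoxyphenyl]propanoate | COc1cc(CC(=C)OCc3ccccc3)c(cc1OCc1ccccc1)[C@H](c1cc(OCc3ccccc3)c(OCc3ccccc3)c(OC)c1)CC(=O)OC | intermediate
19 | potassium enolate of ester 18 (C1 as in 18, enolate geometry not defined) | COc1cc(CC(=C)OCc3ccccc3)c(cc1OCc1ccccc1)[C@H](c1cc(OCc3ccccc3)c(OCc3ccccc3)c(OC)c1)C=C([O-])OC.[K+] | intermediate (not isolated)
20 | methyl (2RS,3S)-3-{5-(benzyloxy)-2-[2-(benzyloxy)prop-2-en-1-yl]-4-methoxyphenyl}-3-[3,4-bis(benzyloxy)-5-methoxyphenyl]-2-hydroxypropanoate (both C2 epimers) | COc1cc(CC(=C)OCc3ccccc3)c(cc1OCc1ccccc1)[C@H](c1cc(OCc3ccccc3)c(OCc3ccccc3)c(OC)c1)C(O)C(=O)OC | intermediate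
21 | methyl (3S)-3-{5-(benzyloxy)-2-[2-(benzyloxy)prop-2-en-1-yl]-4-methoxyphenyl}-3-[3,4-bis(benzyloxy)-5-methoxyphenyl]-2-oxopropanoate | COc1cc(CC(=C)OCc3ccccc3)c(cc1OCc1ccccc1)[C@H](c1cc(OCc3ccccc3)c(OCc3ccccc3)c(OC)c1)C(=O)C(=O)OC | intermediate
22 | methyl (2aR,8S,8aS)-2a,6-bis(benzyloxy)-8-[3,4-bis(benzyloxy)-5-methoxyphenyl]-5-methoxy-2a,3,8,8a-tetrahydro-2H-naphtho[2,3-b]oxete-8a-carboxylate (cis-fused oxetane C2–O2–C10–C3, ring C cis to O2) | COc1cc2c(cc1OCc1ccccc1)[C@H](c1cc(OCc3ccccc3)c(OCc3ccccc3)c(OC)c1)[C@]3(C(=O)OC)OC[C@]3(OCc4ccccc4)C2 | intermediate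
23 | methyl (1S,2S,3R)-3-(acetoxymethyl)-3,7-bis(benzyloxy)-1-[3,4-bis(benzyloxy)-5-methoxyphenyl]-2-hydroxy-6-methoxy-1,2,3,4-tetrahydronaphthalene-2-carboxylate | COc1cc2c(cc1OCc1ccccc1)[C@H](c1cc(OCc3ccccc3)c(OCc3ccccc3)c(OC)c1)[C@@](O)(C(=O)OC)[C@](OCc1ccccc1)(COC(C)=O)C2 | intermediate
24 | (1S,2S,3R)-3,7-bis(benzyloxy)-1-[3,4-bis(benzyloxy)-5-methoxyphenyl]-2-hydroxy-3-(hydroxymethyl)-6-methoxy-1,2,3,4-tetrahydronaphthalene-2-carboxylic acid | COc1cc2c(cc1OCc1ccccc1)[C@H](c1cc(OCc3ccccc3)c(OCc3ccccc3)c(OC)c1)[C@@](O)(C(=O)O)[C@](OCc1ccccc1)(CO)C2 | intermediate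
25 | plicatic acid, (1S,2S,3R)-1-(3,4-dihydroxy-5-methoxyphenyl)-2,3,7-trihydroxy-3-(hydroxymethyl)-6-methoxy-1,2,3,4-tetrahydronaphthalene-2-carboxylic acid | COc1cc2c(cc1O)[C@H](c1cc(O)c(O)c(OC)c1)[C@@](O)(C(=O)O)[C@](O)(CO)C2 | target

## Step count and least certain steps

Total: 16 steps. Longest linear sequence: 11 steps (1, 2, 3, 7, 10, 11, 12, 13, 14, 15, 16).

**Step 13 (key step).** What is most likely to go wrong is α-cleavage of the excited keto ester at the C1–C2 bond, because the diarylmethyl radical is well stabilised. Charge-transfer quenching of the triplet by the two trialkoxyarenes and hydrogen abstraction from the C4 methylene are further competitors, and any of these may outrun the bonding of O2 to C10.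

The fallback forms the C2–C3 bond in the ground state. It sets out from bromide 13 and comes back to the route at 25. The borylation of step 10 (through 17) would be followed in the same flask by Suzuki–Miyaura coupling with 2,3-dibromoprop-1-ene at its allylic bromide, which gives the 2-bromoallyl propanoate F1. Enolate hydroxylation as in step 11 would give the hydroxy ester F2, and Dess–Martin oxidation as in step 12 the 2-bromoallyl keto ester F3. A Nozaki–Hiyama–Kishi cyclisation (CrCl2, NiCl2 2 mol%, DMF, 20 °C) would add the alkenyl species of trivalent chromium at C3 to the C2 ketone under non-basic conditions, closing ring B as the 3-methylidene hydroxy ester F4; the ester should again turn away from ring C. Dihydroxylation (OsO4 cat., N-methylmorpholine N-oxide, acetone/H2O) should occur on the face opposite to the allylic O2 and to ring C and give the triol ester F5. LiOH would give the triol acid F6, and hydrogenolysis as in step 16 would give 25. This fallback gives up the geometric guarantee of the trans diol and relies on facial selectivity in the dihydroxylation.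

**Step 14.** The hindered oxetane may react only under forcing Lewis acid conditions, with loss of benzyl ethers by acetolysis or a cationic 1,2-shift at C3 in place of substitution at C10. The fallback removes the Lewis acid and the acyl donor and reverses the order of steps 14 and 15. It sets out from 22 and comes back at 24. Saponification (LiOH, THF/MeOH/H2O) would give the oxetane acid F9, in which the ring is stable to base. Specific-acid hydrolysis (1 M H2SO4, 1,4-dioxane, 50 °C) would then open the oxetane at C10 with water as the nucleophile and give 24 directly.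

**Step 12.** The doubly benzylic C1–H of keto ester 21 is acidic, so the configuration at C1 may be lost by enolisation during oxidation, work-up or storage. The oxidation cannot be made gentler in kind, so the fallback restores the enantiomeric purity downstream. It sets out from 21 of eroded purity and comes back at 24. The material would be taken through steps 13 to 15 unchanged, since the cycloaddition is diastereoselective for either antipode. Acid 24 would then be crystallised with 1-phenylethylamine (the enantiomer that gives the less soluble salt with (1S,2S,3R)-24) as the 1-phenylethylammonium salt F8, and acidification of the purified salt would return 24.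

**Step 10.** Protodeboronation of the hindered boronate 17, or breakdown of the 2-benzyloxy-π-allyl palladium species in aqueous base, may compete with the coupling. The fallback reverses the polarity of the allyl partner. It sets out from 16 and 13 and comes back at 18. Bu3SnLi (from Bu3SnH and LiN(iPr)2, THF, −78 °C) would displace the chloride of 16 to give the allylstannane F7. Stille coupling of F7 with 13 (Pd(PPh3)4, toluene, 100 °C) would then give 18 without base and without a boron intermediate.

## Further compounds

F1 | step 13 | methyl (3S)-3-[5-(benzyloxy)-2-(2-bromoprop-2-en-1-yl)-4-methoxyphenyl]-3-[3,4-bis(benzyloxy)-5-methoxyphenyl]propanoate | COc1cc(CC(Br)=C)c(cc1OCc1ccccc1)[C@H](c1cc(OCc3ccccc3)c(OCc3ccccc3)c(OC)c1)CC(=O)OC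
F2 | step 13 | methyl (2RS,3S)-3-[5-(benzyloxy)-2-(2-bromoprop-2-en-1-yl)-4-methoxyphenyl]-3-[3,4-bis(benzyloxy)-5-methoxyphenyl]-2-hydroxypropanoate | COc1cc(CC(Br)=C)c(cc1OCc1ccccc1)[C@H](c1cc(OCc3ccccc3)c(OCc3ccccc3)c(OC)c1)C(O)C(=O)OC
F3 | step 13 | methyl (3S)-3-[5-(benzyloxy)-2-(2-bromoprop-2-en-1-yl)-4-methoxyphenyl]-3-[3,4-bis(benzyloxy)-5-methoxyphenyl]-2-oxopropanoate | COc1cc(CC(Br)=C)c(cc1OCc1ccccc1)[C@H](c1cc(OCc3ccccc3)c(OCc3ccccc3)c(OC)c1)C(=O)C(=O)OC
F4 | step 13 | methyl (1S,2S)-7-(benzyloxy)-1-[3,4-bis(benzyloxy)-5-methoxyphenyl]-2-hydroxy-6-methoxy-3-methylidene-1,2,3,4-tetrahydronaphthalene-2-carboxylate | COc1cc2c(cc1OCc1ccccc1)[C@H](c1cc(OCc3ccccc3)c(OCc3ccccc3)c(OC)c1)[C@@](O)(C(=O)OC)C(=C)C2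
F5 | step 13 | methyl (1S,2S,3R)-7-(benzyloxy)-1-[3,4-bis(benzyloxy)-5-methoxyphenyl]-2,3-dihydroxy-3-(hydroxymethyl)-6-methoxy-1,2,3,4-tetrahydronaphthalene-2-carboxylate | COc1cc2c(cc1OCc1ccccc1)[C@H](c1cc(OCc3ccccc3)c(OCc3ccccc3)c(OC)c1)[C@@](O)(C(=O)OC)[C@](O)(CO)C2
F6 | step 13 | (1S,2S,3R)-7-(benzyloxy)-1-[3,4-bis(benzyloxy)-5-methoxyphenyl]-2,3-dihydroxy-3-(hydroxymethyl)-6-methoxy-1,2,3,4-tetrahydronaphthalene-2-carboxylic acid | COc1cc2c(cc1OCc1ccccc1)[C@H](c1cc(OCc3ccccc3)c(OCc3ccccc3)c(OC)c1)[C@@](O)(C(=O)O)[C@](O)(CO)C2
F7 | step 10 | tributyl[2-(benzyloxy)prop-2-en-1-yl]stannane | CCCC[Sn](CCCC)(CCCC)CC(=C)OCc1ccccc1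
F8 | step 12 | 1-phenylethylammonium salt of acid 24 (the structure does not show the hand of the amine) | COc1cc2c(cc1OCc1ccccc1)[C@H](c1cc(OCc3ccccc3)c(OCc3ccccc3)c(OC)c1)[C@@](O)(C([O-])=O)[C@](OCc1ccccc1)(CO)C2.CC([NH3+])c1ccccc1
F9 | step 14 | (2aR,8S,8aS)-2a,6-bis(benzyloxy)-8-[3,4-bis(benzyloxy)-5-methoxyphenyl]-5-methoxy-2a,3,8,8a-tetrahydro-2H-naphtho[2,3-b]oxete-8a-carboxylic acid | COc1cc2c(cc1OCc1ccccc1)[C@H](c1cc(OCc3ccccc3)c(OCc3ccccc3)c(OC)c1)[C@]3(C(=O)O)OC[C@]3(OCc4ccccc4)C2
A1 | alternative 1 | furyl ynone: methyl 5-[(benzyloxy)methyl]-5-[(4-methoxyfuran-2-yl)methyl]-2,2-dimethyl-4-(prop-2-ynoyl)-1,3-dioxolane-4-carboxylate, the two dioxolane carbons configured as C2 and C3 of 25 | O=C(C#C)[C@]1(C(=O)OC)OC(C)(C)O[C@@]1(COCc2ccccc2)Cc1cc(OC)co1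
A2 | alternative 1 | 7-hydroxy-6-methoxy-1-tetralone with C2 and C3 as in 25, O2 and O3 as acetonide, C10 as benzyl ether, methyl ester | COc1cc2c(cc1O)C(=O)[C@]1(C(=O)OC)OC(C)(C)O[C@@]1(COCc3ccccc3)C2
A3 | alternative 2 | 5-[3-(benzyloxy)-4-methoxybenzyl]-2-tert-butyl-5-(3-hydroxyoxetan-3-yl)-1,3-dioxolan-4-one, C5 configured as C2 of 25 | COc1ccc(C[C@]2(O[C@@H](C(C)(C)C)OC2=O)C2(O)COC2)cc1OCc1ccccc1
A4 | alternative 2 | tetralin with C1 as CH2, C2 spiro-fused in a tert-butyl dioxolanone, C3 with OH and CH2OH as in 25, C7 benzyl ether | COc1cc2c(cc1OCc1ccccc1)C[C@]1(O[C@@H](C(C)(C)C)OC1=O)[C@](O)(CO)C2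
A5 | alternative 3 | 1,2-dihydronaphthalene with C1 and C2 as in 25, O2 as bromomethyldimethylsilyl ether, C3–C4 tert-butyldimethylsilyl enol ether, methyl ester, benzyl ethers on the phenols | COc1cc2c(cc1OCc1ccccc1)[C@H](c1cc(OCc3ccccc3)c(OCc3ccccc3)c(OC)c1)[C@@](O[Si](C)(C)CBr)(C(=O)OC)C(O[Si](C)(C)C(C)(C)C)=C2
A6 | alternative 3 | oxasilolane-fused tetralin with C1, C2 and C3 as in 25, O3 as tert-butyldimethylsilyl ether | COc1cc2c(cc1OCc1ccccc1)[C@H](c1cc(OCc3ccccc3)c(OCc3ccccc3)c(OC)c1)[C@]3(C(=O)OC)O[Si](C)(C)C[C@]3(O[Si](C)(C)C(C)(C)C)C2
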